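A one-step world would carry c(target) up to the smaller charge, the solid substrate, but the eta run flattens at 40.6%, that is 8.93 mM.

| flask | solid substrate | partner | protic impurity | temperature | remark | time |
|---|---|---|---|---|---|---|
| eta | 22 mM | 24.2 mM | 22 mM | 25 °C | the very flask that is asked about, followed so far |  |
| theta | 15 mM | 24.2 mM | 22 mM | 25 °C | run made earlier |  |
| flask | 22 mM | 24.2 mM | 22.0 mM | 25 °C |  | 20 min |

| run | time / min | target / % |
|---|---|---|
| eta | 2.00 | 11.4 |
| eta | 4.00 | 25.9 |
| eta | 6.00 | 33.8 |
| eta | 8.00 | 38.6 |
| eta | 10.0 | 39.8 |
| eta | 12.0 | 40.6 |
| theta | 0.500 | 2.1 |
| theta | 1.33 | 9.5 |
| theta | 2.50 | 24.4 |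
| theta | 4.00 | 38.3 |
| theta | 5.00 | 44.2 |
| theta | 8.00 | 52.2 |

(each reading ± 0.5 percentage points)

- Tuesday's: at 20 min add partner, 50.0% of the amount charged, then wait 40 min
- Thursday's: at 20 min take out 90% of the target then present, then wait 40 min
- Monday's: change nothing and wait 40 min more
- Wednesday's: at 20 min raise the temperature by 25 K, then wait 40 min

- given per volume of solution although it is solid: solid substrate
- target that was removed still counts
- at the start none of the solid substrate is in solution
- additions bring no volume worth counting

- target, in percent of the solid substrate first charged, at 20 min
- the remedy with the largest gain of target, or "none" below 2 percentage points (Tuesday's / Thursday's / Monday's / Wednesday's / none)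
- target present, with what was taken out counted in, in percent of the solid substrate first charged, after Tuesday's
- target present, with what was taken out counted in, in percent of the solid substrate first charged, after Wednesday's

The theta run, with less solid, has 7.83 mM at its last reading and is still rising, so c(target) follows the solid charge only weakly. That points to partner as the limiting reagent. But the eta run charged 24.2 mM of partner, more than the target found, so the rest went elsewhere. If protic impurity took it one to one, c(protic impurity) fell to 6.73 mM.

Both consumers react with partner, so it is better to count the fraction of impurity left than the amount lost. Define the split number a as the target made divided by the natural logarithm of charged over remaining impurity; it is a selectivity factor in concentration units. The eta run gives a = 7.54 mM.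

This reckoning takes the flask to stay near its last reading, with nothing for waiting, removal or heating to work on. Fresh partner, 12.1 mM, is reckoned here to split as a to c(protic impurity), with a held at its value from the eta run, an average over that run, so the estimate sends 52.8% to target. That estimate gives 6.39 mM, or 29 percentage points, above the margin.

The forecast, holding that “the protic impurity eats it in competition”, gives 41.3%, Tuesday's, 78% and 41.5%; its figure for Tuesday's is higher than the 69.7% of this reckoning.

The flask gives 41.1%, and Tuesday's gains 38 points, reaching 79.4%, while Wednesday's stays at 41.1%. At 20.0 min the unreacted substrate stands as dissolved substrate, 58.9%, with 0% still solid and 0.0124% of the partner free. With 31% of the impurity left, a gives 40.1% for this flask.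

    solid substrate ⇌ dissolved substrate, rate k1*(cs1 - [dissolved substrate]) while solid is left; crystals form when [dissolved substrate] > cs1 (solubility = 15.0 mM, k = 0.00628 s⁻¹)
    dissolved substrate + partner → target (k = 0.440 L mol⁻¹ s⁻¹, Ea = 38.0 kJ mol⁻¹)
    partner + protic impurity → quenched reagent (k = 0.322 L mol⁻¹ s⁻¹, Ea = 37.0 kJ mol⁻¹)
    (constants at 25 °C)

In the neighbour flask with 5.5 mM of protic impurity, 8.6% of it is left, so a gives 84.2% of target. The computed result is 83.1%.

Readings and results are calculated from invented constants; noise was put on by code.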